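**Retrosynthetic overview**

1. The strategy rests on the central benzene ring of the target: a hydroquinone with OH on C1 and C4, aryloxy groups on C3 and C6 (para to each other, each ortho to one OH) and Br on C2 and C5. A 4-alkenyl-4-hydroxycyclobutenone delivers this 2,5-dioxy-substituted hydroquinone pattern regiospecifically.
2. Target 21 ⇐ octabromide 20 ⇐ bisphenol 18: all eight bromines are introduced last by electrophilic substitution (two on the central ring, three on each outer ring), then the central methyl ethers are cleaved.
3. Central ring ⇐ thermal ring expansion of cyclobutenone 13: the four-membered ring supplies four ring carbons and both ring oxygens, and the aryl vinyl ether supplies the other two carbons.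
4. 13 ⇐ cis-hydrogenation of alkynyl carbinol 12 ⇐ lithium aryloxyacetylide (from phenol 5 and trichloroethylene) + aryl semisquarate 7 ⇐ semisquaric acid ⇐ diisopropyl squarate.
5. Ring order: the outer benzene rings are bought, the cyclobutene comes from the squarate, and the central benzene ring is closed last (step 7).

Key step: step 7

Remark on the chemistry: the sp3 stereocentres that appear on the way (compounds 2, 12, 13, 15) are racemic and all disappear before the achiral target. The outer rings carry no bromine and are protected as benzyl ethers until after step 9, because n-BuLi (step 5) and Pd/H2 (steps 6 and 9) would attack C–Br bonds. Diisopropyl squarate is taken as the commercial ester of squaric acid. The alkene of 13 is Z because it is made by syn-hydrogenation; its geometry is lost when the ring aromatises.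

**Step 1**
Reactants: 1 diisopropyl squarate (3,4-diisopropoxycyclobut-3-ene-1,2-dione)
Product: 3 3-isopropoxycyclobut-3-ene-1,2-dione, via hydroxycyclobutenone 2 (not isolated)
Conditions: LiAlH(OtBu)3, THF, −20 °C; then conc. HCl, CH2Cl2, 20 °C
Reagents that add atoms: water, O
Why: The bulky hydride should add once to a squarate carbonyl (racemic carbinol 2), and acid then ionises the carbinol and expels isopropanol with carbonyl transposition, the established reduction–hydrolysis route from dialkyl squarates to alkyl semisquarates.

**Step 2**
Reactants: 3 3-isopropoxycyclobut-3-ene-1,2-dione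
Product: 4 3-hydroxycyclobut-3-ene-1,2-dione (semisquaric acid)
Conditions: 6 M HCl, THF, 50 °C; evaporate to dryness
Reagents that add atoms: water, O
Why: Acid hydrolysis of the vinylogous isopropyl ester (addition–elimination of water) should give the strong vinylogous acid, which is isolated by evaporation alone.

**Step 3**
Reactants: 4 semisquaric acid; 5 4-(benzyloxy)phenol
Product: 7 3-[4-(benzyloxy)phenoxy]cyclobut-3-ene-1,2-dione, via semisquaric chloride 6 (not isolated)
Conditions: (COCl)2, DMF (cat.), CH2Cl2, 0 → 20 °C; then 5, 2,6-lutidine, CH2Cl2, −40 → 0 °C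
Reagents that add atoms: none
Why: Vilsmeier-type chlorination of the vinylogous acid gives the vinylogous acyl chloride 6, and addition–elimination by the phenol in the presence of a hindered base should give the aryl ester, as in the esterification of squaric acid dichloride.

**Step 4**
Reactants: 5 4-(benzyloxy)phenol; 8 trichloroethylene
Product: 9 1-(benzyloxy)-4-{[(E)-1,2-dichloroethenyl]oxy}benzene
Conditions: K2CO3, DMF, 70 °C
Reagents that add atoms: none
Why: Base converts trichloroethylene into dichloroacetylene in situ and the phenoxide adds anti across it (vinylic substitution by elimination–addition), the standard route to (E)-1,2-dichlorovinyl aryl ethers.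

**Step 5**
Reactants: 9 (E)-1,2-dichlorovinyl ether; 7 aryl semisquarate
Product: 12 4-{[4-(benzyloxy)phenoxy]ethynyl}-3-[4-(benzyloxy)phenoxy]-4-hydroxycyclobut-2-en-1-one, via chloroalkynyl ether 10 (not isolated), via lithium aryloxyacetylide 11 (not isolated)
Conditions: n-BuLi (2.0 equiv), THF, −78 → −40 °C; then cannulate into 7, THF, −78 °C; aq. NH4Cl at −78 °C
Reagents that add atoms: none
Why: Deprotonation, loss of LiCl and chlorine–lithium exchange turn the dichlorovinyl ether into the lithium ynolate-ether acetylide, which as a hard nucleophile should undergo 1,2-addition at the ketone-like carbonyl next to the aryloxy-bearing carbon (the vinylogous ester carbonyl is deactivated), giving the tertiary carbinol as a racemate with the regiochemistry that later places the two aryloxy groups para.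

**Step 6**
Reactants: 12 alkynyl carbinol
Product: 13 3-[4-(benzyloxy)phenoxy]-4-{(Z)-2-[4-(benzyloxy)phenoxy]ethenyl}-4-hydroxycyclobut-2-en-1-one (racemic)
Conditions: H2 (1 atm), Pd/CaCO3 poisoned with Pb(OAc)2 (Lindlar catalyst), quinoline, EtOAc, 0 °C
Reagents that add atoms: none
Why: Lindlar semihydrogenation (syn addition of H2 to the alkynyl ether on poisoned palladium) should give the Z-enol ether without touching the benzyl ethers or the vinylogous ester double bond, and the carbinol centre stays racemic and unchanged.

**Step 7**
Reactants: 13 (Z)-alkenyl hydroxycyclobutenone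
Product: 16 2,5-bis[4-(benzyloxy)phenoxy]benzene-1,4-diol, via dienylketene 14 (not isolated), via cyclohexadienone 15 (not isolated)
Conditions: PhMe (degassed, dilute), 110 °C, Ar
Reagents that add atoms: none
Why: Heating opens the cyclobutenone by a conrotatory four-electron electrocyclic reaction in which the C4 hydroxyl, as the donor, turns outward and the alkenyl group inward, giving dienylketene 14. Its ketene carbon then bonds to the aryloxy-bearing vinyl carbon in a disrotatory six-electron electrocyclisation, which closes the central six-membered ring as cyclohexadienone 15, and enolisation of its C6–H aromatises it to hydroquinone 16. The closest known reaction type is the Moore rearrangement of 4-alkenyl-4-hydroxycyclobutenones, including cycloalkenyl and 2-furyl cases in which the reacting alkene carbon carries a cis substituent or an oxygen. The only new stereocentre (C6 of 15) is transient and racemic and the alkene geometry is lost, so neither needs control. The step needs outward rotation of the hydroxyl rather than of the alkenyl group (otherwise the ketene is trapped as a butenolide) and enolisation of 15 rather than loss of aryloxide; the donor hydroxyl should secure the first and the neutral, base-free, non-polar medium the second. The para relationship of the two aryloxy groups is already fixed in 13 by the aryloxy group on C3 and the addition site of step 5.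

**Step 8**
Reactants: 16 2,5-bis[4-(benzyloxy)phenoxy]benzene-1,4-diol
Product: 17 1,4-bis[4-(benzyloxy)phenoxy]-2,5-dimethoxybenzene
Conditions: MeI, K2CO3, DMF (degassed), 20 °C, Ar
Reagents that add atoms: iodomethane, CI
Why: Williamson O-methylation caps the air-sensitive hydroquinone so that the later bromination cannot oxidise the central ring to a quinone and the aryloxy oxygens remain electron donors toward the outer rings.

**Step 9**
Reactants: 17 dimethyl ether
Product: 18 4,4'-[(2,5-dimethoxy-1,4-phenylene)bis(oxy)]diphenol
Conditions: H2 (1 atm), Pd/C, EtOAc–MeOH, 20 °C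
Reagents that add atoms: none
Why: Hydrogenolysis of the benzyl ethers over Pd/C, done before any bromine is present, should free the outer phenols whose hydroxyl groups direct the bromination.

**Step 10**
Reactants: 18 bisphenol
Product: 20 4,4'-[(2,5-dibromo-3,6-dimethoxy-1,4-phenylene)bis(oxy)]bis(2,3,6-tribromophenol), via hexabromide 19 (not isolated)
Conditions: Br2 (6.1 equiv), CH2Cl2–AcOH, 0 → 20 °C; then Br2 (2.1 equiv), FeBr3 (cat.), 40 °C; aq. NaHSO3
Reagents that add atoms: bromine, BrBr
Why: Electrophilic aromatic bromination should follow the order of activation: the two free positions of the tetra-oxygenated central ring and the four positions ortho to the outer hydroxyls react first (hexabromide 19), the FeBr3-catalysed second stage places one bromine ortho to the diaryl ether oxygen on each outer ring, and the last C–H of each ring, then meta to the new bromine on a tribrominated ring, is deactivated enough for the sequence to stop at eight bromines.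

**Step 11**
Reactants: 20 octabromide dimethyl ether
Product: 21 2,5-dibromo-3,6-bis(2,3,5-tribromo-4-hydroxyphenoxy)benzene-1,4-diol (target, CNP0163357.0)
Conditions: BBr3, CH2Cl2, −78 → 20 °C; then H2O
Reagents that add atoms: none
Why: Lewis-acid ether cleavage with BBr3 should remove the two hindered central methyl ethers while aryl bromides and diaryl ethers are inert, giving the hydroquinone without any redox step.

**Compound list**

1 | diisopropyl squarate (3,4-diisopropoxycyclobut-3-ene-1,2-dione) | CC(C)OC1=C(OC(C)C)C(=O)C1=O | starting material
2 | 4-hydroxy-2,3-diisopropoxycyclobut-2-en-1-one (racemic, one enantiomer drawn) | CC(C)OC1=C(OC(C)C)[C@@H](O)C1=O | intermediate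
3 | 3-isopropoxycyclobut-3-ene-1,2-dione | CC(C)OC1=CC(=O)C1=O | intermediate
4 | 3-hydroxycyclobut-3-ene-1,2-dione (semisquaric acid) | OC1=CC(=O)C1=O | intermediate
5 | 4-(benzyloxy)phenol | Oc1ccc(OCc2ccccc2)cc1 | starting material
6 | 3-chlorocyclobut-3-ene-1,2-dione (semisquaric chloride) | ClC1=CC(=O)C1=O | intermediate
7 | 3-[4-(benzyloxy)phenoxy]cyclobut-3-ene-1,2-dione | O=C1C=C(Oc2ccc(OCc3ccccc3)cc2)C1=O | intermediate
8 | trichloroethylene | ClC=C(Cl)Cl | starting material
9 | 1-(benzyloxy)-4-{[(E)-1,2-dichloroethenyl]oxy}benzene | Cl/C=C(/Cl)Oc1ccc(OCc2ccccc2)cc1 | intermediate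
10 | 1-(benzyloxy)-4-[(chloroethynyl)oxy]benzene | ClC#COc1ccc(OCc2ccccc2)cc1 | intermediate
11 | lithium [4-(benzyloxy)phenoxy]acetylide | [Li]C#COc1ccc(OCc2ccccc2)cc1 | intermediate
12 | 4-{[4-(benzyloxy)phenoxy]ethynyl}-3-[4-(benzyloxy)phenoxy]-4-hydroxycyclobut-2-en-1-one (racemic, one enantiomer drawn) | O=C1C=C(Oc2ccc(OCc3ccccc3)cc2)[C@]1(O)C#COc1ccc(OCc2ccccc2)cc1 | intermediate
13 | 3-[4-(benzyloxy)phenoxy]-4-{(Z)-2-[4-(benzyloxy)phenoxy]ethenyl}-4-hydroxycyclobut-2-en-1-one (racemic, one enantiomer drawn) | O=C1C=C(Oc2ccc(OCc3ccccc3)cc2)[C@]1(O)/C=C\Oc1ccc(OCc2ccccc2)cc1 | intermediate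
14 | dienylketene: (3Z,5Z)-3,6-bis[4-(benzyloxy)phenoxy]-4-hydroxyhexa-1,3,5-trien-1-one | O=C=C/C(Oc1ccc(OCc2ccccc2)cc1)=C(\C=C/Oc1ccc(OCc2ccccc2)cc1)O | intermediate
15 | 3,6-bis[4-(benzyloxy)phenoxy]-4-hydroxycyclohexa-2,4-dien-1-one (racemic, one enantiomer drawn) | O=C1C=C(Oc2ccc(OCc3ccccc3)cc2)C(O)=C[C@@H]1Oc1ccc(OCc2ccccc2)cc1 | intermediate
16 | 2,5-bis[4-(benzyloxy)phenoxy]benzene-1,4-diol | Oc1cc(Oc2ccc(OCc3ccccc3)cc2)c(O)cc1Oc1ccc(OCc2ccccc2)cc1 | intermediate
17 | 1,4-bis[4-(benzyloxy)phenoxy]-2,5-dimethoxybenzene | COc1cc(Oc2ccc(OCc3ccccc3)cc2)c(OC)cc1Oc1ccc(OCc2ccccc2)cc1 | intermediate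
18 | 4,4'-[(2,5-dimethoxy-1,4-phenylene)bis(oxy)]diphenol | COc1cc(Oc2ccc(O)cc2)c(OC)cc1Oc1ccc(O)cc1 | intermediate
19 | 4,4'-[(2,5-dibromo-3,6-dimethoxy-1,4-phenylene)bis(oxy)]bis(2,6-dibromophenol) | COc1c(Br)c(Oc2cc(Br)c(O)c(Br)c2)c(OC)c(Br)c1Oc1cc(Br)c(O)c(Br)c1 | intermediate
20 | 4,4'-[(2,5-dibromo-3,6-dimethoxy-1,4-phenylene)bis(oxy)]bis(2,3,6-tribromophenol) | COc1c(Br)c(Oc2cc(Br)c(O)c(Br)c2Br)c(OC)c(Br)c1Oc1cc(Br)c(O)c(Br)c1Br | intermediate
21 | 2,5-dibromo-3,6-bis(2,3,5-tribromo-4-hydroxyphenoxy)benzene-1,4-diol | Oc1c(Br)cc(Oc2c(O)c(Br)c(Oc3cc(Br)c(O)c(Br)c3Br)c(O)c2Br)c(Br)c1Br | target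

**Step count**

Total steps: 11. Longest linear sequence: 10 (steps 1, 2, 3, 5, 6, 7, 8, 9, 10, 11); step 4 is the side branch.

**Steps most likely to fail, with fallbacks**

Step 10. The last bromine on each outer ring, next to the ether oxygen, enters a ring that already holds two bromines. The reaction may therefore stall at fewer than eight bromines, run on to a fourth bromine on an outer ring, or attack ipso to the ether oxygen para to the free hydroxyl and cleave the ether. The fallback separates the difficult bromination from the easy ones by switching the outer oxygens between acylated and free states. It sets out from 18 and returns at 20. Acetylation (Ac2O, pyridine) should give the diacetate F1, in which the ether oxygen is the strongest donor on each outer ring and no free phenol is present. Br2 (4 equiv, FeBr3 cat., CH2Cl2) should then brominate the two central-ring positions and one position ortho to the ether oxygen on each outer ring, and stop there because the second such position is meta to the new bromine (tetrabromide F2). Methanolysis (K2CO3, MeOH) frees the phenols to give the bis(3-bromophenol) F3. Br2 (4 equiv, AcOH, 20 °C) then fills the two positions ortho to each hydroxyl under mild conditions and gives 20.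

Step 7. The ring opening may turn the alkenyl group outward, after which the hydroxyl lactonises the ketene. The dienone may also expel aryloxide instead of enolising, and the electron-rich hydroquinone may be oxidised by air during isolation. The fallback forms the two diaryl ether bonds on a bought central ring by cross-coupling. It sets out from phenol 5 and returns at 17. Double Ullmann etherification of 5 with 1,4-dibromo-2,5-dimethoxybenzene F4 (CuI, picolinic acid, Cs2CO3, DMSO, 100 °C) should give 17 directly.

Step 6. The hydrogenation may run past the enol ether or be unselective, and the β-aryloxyvinyl carbinol may rearrange under traces of acid on the catalyst support or on silica. The fallback makes the Z-alkenyl nucleophile first and adds it to the dione, so no alkyne is reduced in the presence of the cyclobutenone. It sets out from 9 (with 7) and returns at 13. Treatment of 9 with n-BuLi (2 equiv, THF, −78 °C) and a methanol quench should give the terminal ynol ether F5, to be used at once. Radical hydrostannylation (Bu3SnH, AIBN cat., PhH, 70 °C) should give the (Z)-vinylstannane F6 by anti addition. Tin–lithium exchange (n-BuLi, THF, −78 °C) gives the (Z)-vinyllithium F7, in which lithium and aryloxy are cis and cannot eliminate anti-periplanar. Addition of F7 to 7 at −78 °C and a cold NH4Cl quench should give 13.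

**Further compounds**

F1 | step 10 | [(2,5-dimethoxy-1,4-phenylene)bis(oxy)]bis(4,1-phenylene) diacetate | COc1cc(Oc2ccc(OC(C)=O)cc2)c(OC)cc1Oc1ccc(OC(C)=O)cc1
F2 | step 10 | [(2,5-dibromo-3,6-dimethoxy-1,4-phenylene)bis(oxy)]bis(3-bromo-4,1-phenylene) diacetate | COc1c(Br)c(Oc2ccc(OC(C)=O)cc2Br)c(OC)c(Br)c1Oc1ccc(OC(C)=O)cc1Br
F3 | step 10 | 4,4'-[(2,5-dibromo-3,6-dimethoxy-1,4-phenylene)bis(oxy)]bis(3-bromophenol) | COc1c(Br)c(Oc2ccc(O)cc2Br)c(OC)c(Br)c1Oc1ccc(O)cc1Br
F4 | step 7 | 1,4-dibromo-2,5-dimethoxybenzene | COc1cc(Br)c(OC)cc1Br
F5 | step 6 | 1-(benzyloxy)-4-(ethynyloxy)benzene | C#COc1ccc(OCc2ccccc2)cc1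
F6 | step 6 | tributyl{(Z)-2-[4-(benzyloxy)phenoxy]ethenyl}stannane | CCCC[Sn](CCCC)(CCCC)/C=C\Oc1ccc(OCc2ccccc2)cc1
F7 | step 6 | {(Z)-2-[4-(benzyloxy)phenoxy]ethenyl}lithium | [Li]/C=C\Oc1ccc(OCc2ccccc2)cc1
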